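**Retrosynthetic overview**
- Feature: ring A is a cyclohexenone (C1 = ketone, C2=C3, then C4–C6). Its tetrasubstituted C2=C3 bond holds the secondary carbon CH(CH3)CO2H on C2 and the quaternary carbon C1' of ring B (1,3,3-trimethylcyclohexane) on C3. C2 and C3 are therefore read as the two carbons of an unsymmetrical internal alkyne, and C4–C5–C6–C1(=O) as cyclobutanone.
- Key disconnection C1–C2 and C3–C4: nickel-catalysed insertion of that alkyne into a C(=O)–CH2 bond of cyclobutanone (formal [4+2], two-carbon ring expansion).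
- The alkyne comes from Sonogashira union of a C5 alkyne, made from methyl (S)-3-hydroxy-2-methylpropanoate (side-chain centre bought), with dimedone enol triflate. Catalytic asymmetric 1,4-methylation then sets C1', and tosylhydrazone deoxygenation removes the ketone.
- End game: C6 silyl dienol ether, catalytic asymmetric hydroxymethylation (sets C6), formate, desilylation, CH2OH → CO2H. Ring B is bought with dimedone; ring A is the only ring made, in the key step.

Key step: step 9

Assumption: the sense of induction of the two chiral catalysts (steps 6 and 11) on these substrates is inferred from the closest model substrates; both ligands exist in either mirror-image form, and the antipode meant is the one that gives the configuration drawn.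

**Step 1**
Reactants: 1 methyl (2S)-3-hydroxy-2-methylpropanoate
Product: 2 methyl (2S)-3-[(tert-butyldimethylsilyl)oxy]-2-methylpropanoate
Conditions: TBSCl, imidazole, CH2Cl2, 0 °C → rt
Reagents that add atoms: tert-butyldimethylsilyl chloride, CC(C)(C)[Si](C)(C)Cl
Why: Imidazole-promoted O-silylation of a primary alcohol; the stereocentre, which becomes the CH(CH3) carbon on C2 of ring A, is bought in and is not touched.

**Step 2**
Reactants: 2 methyl (2S)-3-[(tert-butyldimethylsilyl)oxy]-2-methylpropanoate
Product: 3 (2S)-3-[(tert-butyldimethylsilyl)oxy]-2-methylpropanal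
Conditions: iBu2AlH (1.05 equiv), CH2Cl2, −78 °C; aq. potassium sodium tartrate
Reagents that add atoms: none
Why: Low-temperature half-reduction of an ester with iBu2AlH holds the aldehyde oxidation level until work-up, and the configurationally sensitive α-methyl aldehyde is used at once without chromatography.

**Step 3**
Reactants: 3 (2S)-3-[(tert-butyldimethylsilyl)oxy]-2-methylpropanal
Product: 4 tert-butyldimethyl{[(2R)-2-methylbut-3-yn-1-yl]oxy}silane
Conditions: dimethyl (1-diazo-2-oxopropyl)phosphonate, K2CO3, MeOH, 0 °C → rt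
Reagents that add atoms: dimethyl (1-diazo-2-oxopropyl)phosphonate, CC(=O)C(=[N+]=[N-])P(=O)(OC)OC
Why: Ohira–Bestmann homologation turns CHO into C≡CH under mild carbonate conditions that α-methyl-β-silyloxy aldehydes tolerate without loss of configuration; the descriptor changes from S to R only through the priority rules.

**Step 4**
Reactants: 5 dimedone (5,5-dimethylcyclohexane-1,3-dione)
Product: 6 5,5-dimethyl-3-oxocyclohex-1-en-1-yl trifluoromethanesulfonate
Conditions: Tf2O, pyridine, CH2Cl2, −78 → 0 °C
Reagents that add atoms: trifluoromethanesulfonic anhydride, O=S(=O)(C(F)(F)F)OS(=O)(=O)C(F)(F)F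
Why: O-Triflation of the enol form of a symmetrical cyclic 1,3-diketone, which can give only one vinylogous acyl triflate.

**Step 5**
Reactants: 4 tert-butyldimethyl{[(2R)-2-methylbut-3-yn-1-yl]oxy}silane; 6 5,5-dimethyl-3-oxocyclohex-1-en-1-yl trifluoromethanesulfonate
Product: 7 3-{(3R)-4-[(tert-butyldimethylsilyl)oxy]-3-methylbut-1-yn-1-yl}-5,5-dimethylcyclohex-2-en-1-one
Conditions: PdCl2(PPh3)2 (3 mol %), CuI (6 mol %), Et3N, THF, rt
Reagents that add atoms: none
Why: Sonogashira coupling, in which the electron-poor enol triflate adds oxidatively to zerovalent palladium at room temperature and the neutral amine medium leaves the propargylic stereocentre and the silyl ether alone.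

**Step 6**
Reactants: 7 3-{(3R)-4-[(tert-butyldimethylsilyl)oxy]-3-methylbut-1-yn-1-yl}-5,5-dimethylcyclohex-2-en-1-one
Product: 9 (3R)-3-{(3R)-4-[(tert-butyldimethylsilyl)oxy]-3-methylbut-1-yn-1-yl}-3,5,5-trimethylcyclohexan-1-one, via bromomagnesium enolate 8 (not isolated)
Conditions: MeMgBr (Et2O, 1.5 equiv), Cu(OTf)2 (6 mol %), 1-(1-hydroxy-4-methylpentan-2-yl)-3-mesityl-4,5-dihydroimidazolium hexafluorophosphate (single enantiomer, 9 mol %), CH2Cl2, −10 °C; aq. NH4Cl
Reagents that add atoms: methylmagnesium bromide, C[Mg]Br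
Why: Copper/N-heterocyclic-carbene-catalysed asymmetric conjugate addition of a Grignard reagent, established for cyclic β-alkynyl enones, delivers the alkyl group to the β-carbon (1,4) and not to the alkyne terminus (1,6); the new quaternary centre (3R here, later C1' of ring B) is set by the chiral carbene on copper, because the side-chain centre across the linear alkyne is too remote to bias the faces.

**Step 7**
Reactants: 9 (3R)-3-{(3R)-4-[(tert-butyldimethylsilyl)oxy]-3-methylbut-1-yn-1-yl}-3,5,5-trimethylcyclohexan-1-one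
Product: 10 N-tosylhydrazone of 9
Conditions: TsNHNH2 (1.1 equiv), EtOH, rt → 50 °C
Reagents that add atoms: 4-methylbenzenesulfonohydrazide, Cc1ccc(cc1)S(=O)(=O)NN
Why: Hydrazone condensation of a saturated ketone flanked by two CH2 groups needs no added acid, touches no stereocentre, and the C=N geometry is of no consequence.

**Step 8**
Reactants: 10 N-tosylhydrazone of 9
Product: 12 tert-butyldimethyl({(2R)-2-methyl-4-[(1S)-1,3,3-trimethylcyclohexyl]but-3-yn-1-yl}oxy)silane, via alkyl diazene 11 (not isolated)
Conditions: catecholborane (3 equiv), CHCl3, −10 → 0 °C; then NaOAc·3H2O, reflux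
Reagents that add atoms: none
Why: In this mild tosylhydrazone deoxygenation catecholborane delivers hydride to C=N at a temperature at which the hindered internal alkyne is not hydroborated, and acetate then triggers loss of sulfinate to diazene 11, which extrudes N2 and leaves CH2; the quaternary centre is a spectator and its descriptor changes from R to S only through the priority rules.

**Step 9**
Reactants: 12 tert-butyldimethyl({(2R)-2-methyl-4-[(1S)-1,3,3-trimethylcyclohexyl]but-3-yn-1-yl}oxy)silane; 13 cyclobutanone
Product: 16 2-{(2R)-1-[(tert-butyldimethylsilyl)oxy]propan-2-yl}-3-[(1S)-1,3,3-trimethylcyclohexyl]cyclohex-2-en-1-one, via spiro oxanickelacyclopentene 14 (not isolated), via seven-membered nickelacycle 15 (not isolated)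
Conditions: Ni(cod)2 (20 mol %), PCy3 (40 mol %), 13 (4 equiv), toluene, 100 °C, sealed tube
Reagents that add atoms: none
Why: Zerovalent nickel carrying PCy3 binds alkyne 12 and the strained, electrophilic carbonyl group of 13 and couples them by oxidative cyclisation to oxanickelacyclopentene 14, in which the former carbonyl carbon (C1) is bonded to the alkyne carbon bearing CH(CH3)CH2OTBS (C2) while the alkyne carbon next to the quaternary centre (C3) stays on nickel. β-Carbon elimination from the nickel alkoxide, paid for by release of cyclobutane strain, cuts one C1–CH2 bond, restores the C1 ketone and gives the seven-membered alkyl(alkenyl)nickelacycle 15 (Ni–C4H2 and Ni–C3). Ring A is then closed by C(sp2)–C(sp3) reductive elimination between C3 and C4, a ring contraction of 15 that completes an intermolecular formal [4+2] two-carbon ring expansion and places C2=C3 inside the ring, so no alkene geometry arises. The closest known reaction is the Ni(cod)2/trialkylphosphine-catalysed insertion of internal dialkyl alkynes into 3-substituted cyclobutanones; a doubly branched alkyne and a cyclobutanone without 3-substituents stretch its tested range, which is why the catalyst loading is high and the cheap, volatile ketone is used in excess in a closed vessel. No stereocentre is formed, and the two existing ones are sp3 carbons outside the reacting atoms, with no acid, base or hydride source present that could scramble them. The step needs regioselective insertion, secured by the size difference between the quaternary carbon and the CH(CH3) carbon (the larger group ends up next to nickel, away from the forming C1–C2 bond), and it needs reductive elimination to outrun β-hydride elimination from the Ni–CH2–CH2 unit of 15, which the bulky electron-rich phosphine and the cyclic constraint should favour.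

**Step 10**
Reactants: 16 2-{(2R)-1-[(tert-butyldimethylsilyl)oxy]propan-2-yl}-3-[(1S)-1,3,3-trimethylcyclohexyl]cyclohex-2-en-1-one
Product: 18 [(6-{(2R)-1-[(tert-butyldimethylsilyl)oxy]propan-2-yl}-5-[(1S)-1,3,3-trimethylcyclohexyl]cyclohexa-1,5-dien-1-yl)oxy]trimethylsilane, via lithium dienolate 17 (not isolated)
Conditions: LiN(iPr)2 (1.2 equiv), THF, −78 °C; TMSCl (1.5 equiv), −78 → 0 °C; cold aq. NaHCO3/pentane, used crude
Reagents that add atoms: chlorotrimethylsilane, C[Si](C)(C)Cl
Why: Kinetic deprotonation of the enone with the hindered amide base takes place at the α' carbon C6 rather than at the shielded γ carbon C4, and O-silylation of dienolate 17 fixes the cross-conjugated 2-silyloxydiene.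

**Step 11**
Reactants: 18 the trimethylsilyl dienol ether of 16
Product: 19 (6S)-2-{(2R)-1-[(tert-butyldimethylsilyl)oxy]propan-2-yl}-6-(hydroxymethyl)-3-[(1S)-1,3,3-trimethylcyclohexyl]cyclohex-2-en-1-one
Conditions: aq. HCHO (37 %, 5 equiv), Sc(OTf)3 (10 mol %), 6,6'-bis(1-hydroxy-2,2-dimethylpropyl)-2,2'-bipyridine (single enantiomer, 12 mol %), DME/H2O 9:1, −20 °C
Reagents that add atoms: formaldehyde, C=O
Why: Catalytic asymmetric Mukaiyama aldol reaction with aqueous formaldehyde under a water-compatible chiral scandium–bipyridine Lewis acid is a known hydroxymethylation of ketone silyl enol ethers; the C6 centre (S) is set by the catalyst, which differentiates the faces of the C6=C1 enol ether, because the existing centres are too remote to do so.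

**Step 12**
Reactants: 19 the (6S)-6-(hydroxymethyl) enone
Product: 20 (6S)-2-{(2R)-1-[(tert-butyldimethylsilyl)oxy]propan-2-yl}-6-[(formyloxy)methyl]-3-[(1S)-1,3,3-trimethylcyclohexyl]cyclohex-2-en-1-one
Conditions: AcOCHO (3 equiv), pyridine, CH2Cl2, 0 °C
Reagents that add atoms: acetic formic anhydride, CC(=O)OC=O
Why: In O-formylation with the mixed anhydride only the far more electrophilic formyl group is transferred, and the weak base at 0 °C avoids retro-aldol cleavage, β-elimination and epimerisation at C6.

**Step 13**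
Reactants: 20 the silyl ether formate
Product: 21 (6S)-6-[(formyloxy)methyl]-2-[(2R)-1-hydroxypropan-2-yl]-3-[(1S)-1,3,3-trimethylcyclohexyl]cyclohex-2-en-1-one
Conditions: HF·pyridine, pyridine, THF, 0 °C → rt
Reagents that add atoms: none
Why: Fluoride-driven cleavage of a primary TBS ether in a buffered, weakly acidic medium, chosen over basic fluoride sources, spares the formate ester and the base-sensitive β-acyloxy ketone.

**Step 14**
Reactants: 21 the primary alcohol
Product: 22 (6S)-6-[(formyloxy)methyl]-2-[(2R)-1-oxopropan-2-yl]-3-[(1S)-1,3,3-trimethylcyclohexyl]cyclohex-2-en-1-one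
Conditions: TEMPO (10 mol %), PhI(OAc)2 (1.2 equiv), CH2Cl2, rt; used directly
Reagents that add atoms: none
Why: Oxoammonium (TEMPO) oxidation of a primary alcohol stops at the aldehyde in dry CH2Cl2 and is close to neutral, so the α-centre of the β,γ-unsaturated aldehyde, C6 and the formate should all persist.

**Step 15**
Reactants: 22 the aldehyde
Product: 23 (2R)-2-{(5S)-5-[(formyloxy)methyl]-6-oxo-2-[(1S)-1,3,3-trimethylcyclohexyl]cyclohex-1-en-1-yl}propanoic acid (target)
Conditions: NaClO2, NaH2PO4, 2-methylbut-2-ene, t-BuOH/H2O, 0 °C → rt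
Reagents that add atoms: sodium chlorite, [Na+].[O-]Cl=O
Why: Pinnick oxidation converts the aldehyde into the acid at about pH 4 without enolisation, the scavenger protects the tetrasubstituted alkene from hypochlorite, and a primary formate should survive the short exposure to the buffer.

**Compound list**
1 | methyl (2S)-3-hydroxy-2-methylpropanoate | C[C@@H](CO)C(=O)OC | starting material
2 | methyl (2S)-3-[(tert-butyldimethylsilyl)oxy]-2-methylpropanoate | C[C@@H](CO[Si](C)(C)C(C)(C)C)C(=O)OC | intermediate
3 | (2S)-3-[(tert-butyldimethylsilyl)oxy]-2-methylpropanal | C[C@@H](CO[Si](C)(C)C(C)(C)C)C=O | intermediate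
4 | tert-butyldimethyl{[(2R)-2-methylbut-3-yn-1-yl]oxy}silane | C[C@@H](CO[Si](C)(C)C(C)(C)C)C#C | intermediate
5 | dimedone (5,5-dimethylcyclohexane-1,3-dione) | CC1(C)CC(=O)CC(=O)C1 | starting material
6 | 5,5-dimethyl-3-oxocyclohex-1-en-1-yl trifluoromethanesulfonate | CC1(C)CC(=O)C=C(OS(=O)(=O)C(F)(F)F)C1 | intermediate
7 | 3-{(3R)-4-[(tert-butyldimethylsilyl)oxy]-3-methylbut-1-yn-1-yl}-5,5-dimethylcyclohex-2-en-1-one | C[C@@H](CO[Si](C)(C)C(C)(C)C)C#CC1=CC(=O)CC(C)(C)C1 | intermediate
8 | bromomagnesium enolate of 9 (C1–OMgBr, C1=C2, quaternary C3 already R) | C[C@@H](CO[Si](C)(C)C(C)(C)C)C#C[C@@]1(C)C=C(O[Mg]Br)CC(C)(C)C1 | intermediate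
9 | (3R)-3-{(3R)-4-[(tert-butyldimethylsilyl)oxy]-3-methylbut-1-yn-1-yl}-3,5,5-trimethylcyclohexan-1-one | C[C@@H](CO[Si](C)(C)C(C)(C)C)C#C[C@@]1(C)CC(=O)CC(C)(C)C1 | intermediate
10 | N-tosylhydrazone of 9 (C=N geometry not defined) | C[C@@H](CO[Si](C)(C)C(C)(C)C)C#C[C@@]1(C)CC(=NNS(=O)(=O)c2ccc(C)cc2)CC(C)(C)C1 | intermediate
11 | alkyl diazene (CH–N=NH in place of the C=O of 9, configuration at that CH not defined) | C[C@@H](CO[Si](C)(C)C(C)(C)C)C#C[C@@]1(C)CC(N=N)CC(C)(C)C1 | intermediate
12 | tert-butyldimethyl({(2R)-2-methyl-4-[(1S)-1,3,3-trimethylcyclohexyl]but-3-yn-1-yl}oxy)silane | C[C@@H](CO[Si](C)(C)C(C)(C)C)C#C[C@@]1(C)CCCC(C)(C)C1 | intermediate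
13 | cyclobutanone | O=C1CCC1 | starting material
14 | spiro oxanickelacyclopentene (ring Ni–O–C1–C2=C3, C1 spiro to the intact cyclobutane, PCy3 on nickel not drawn) | C[C@@H](CO[Si](C)(C)C(C)(C)C)C1=C([C@@]2(C)CCCC(C)(C)C2)[Ni]OC13CCC3 | intermediate
15 | seven-membered alkyl(alkenyl)nickelacycle (ring Ni–C4–C5–C6–C1(=O)–C2=C3, PCy3 on nickel not drawn) | C[C@@H](CO[Si](C)(C)C(C)(C)C)C1=C([C@@]2(C)CCCC(C)(C)C2)[Ni]CCCC1=O | intermediate
16 | 2-{(2R)-1-[(tert-butyldimethylsilyl)oxy]propan-2-yl}-3-[(1S)-1,3,3-trimethylcyclohexyl]cyclohex-2-en-1-one | C[C@@H](CO[Si](C)(C)C(C)(C)C)C1=C([C@@]2(C)CCCC(C)(C)C2)CCCC1=O | intermediate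
17 | lithium cross-conjugated dienolate of 16 (C1–OLi, C1=C6) | C[C@@H](CO[Si](C)(C)C(C)(C)C)C1=C([C@@]2(C)CCCC(C)(C)C2)CCC=C1O[Li] | intermediate
18 | [(6-{(2R)-1-[(tert-butyldimethylsilyl)oxy]propan-2-yl}-5-[(1S)-1,3,3-trimethylcyclohexyl]cyclohexa-1,5-dien-1-yl)oxy]trimethylsilane | C[C@@H](CO[Si](C)(C)C(C)(C)C)C1=C([C@@]2(C)CCCC(C)(C)C2)CCC=C1O[Si](C)(C)C | intermediate
19 | (6S)-2-{(2R)-1-[(tert-butyldimethylsilyl)oxy]propan-2-yl}-6-(hydroxymethyl)-3-[(1S)-1,3,3-trimethylcyclohexyl]cyclohex-2-en-1-one | C[C@@H](CO[Si](C)(C)C(C)(C)C)C1=C([C@@]2(C)CCCC(C)(C)C2)CC[C@@H](CO)C1=O | intermediate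
20 | (6S)-2-{(2R)-1-[(tert-butyldimethylsilyl)oxy]propan-2-yl}-6-[(formyloxy)methyl]-3-[(1S)-1,3,3-trimethylcyclohexyl]cyclohex-2-en-1-one | C[C@@H](CO[Si](C)(C)C(C)(C)C)C1=C([C@@]2(C)CCCC(C)(C)C2)CC[C@@H](COC=O)C1=O | intermediate
21 | (6S)-6-[(formyloxy)methyl]-2-[(2R)-1-hydroxypropan-2-yl]-3-[(1S)-1,3,3-trimethylcyclohexyl]cyclohex-2-en-1-one | C[C@@H](CO)C1=C([C@@]2(C)CCCC(C)(C)C2)CC[C@@H](COC=O)C1=O | intermediate
22 | (6S)-6-[(formyloxy)methyl]-2-[(2R)-1-oxopropan-2-yl]-3-[(1S)-1,3,3-trimethylcyclohexyl]cyclohex-2-en-1-one | C[C@@H](C=O)C1=C([C@@]2(C)CCCC(C)(C)C2)CC[C@@H](COC=O)C1=O | intermediate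
23 | (2R)-2-{(5S)-5-[(formyloxy)methyl]-6-oxo-2-[(1S)-1,3,3-trimethylcyclohexyl]cyclohex-1-en-1-yl}propanoic acid | C[C@@H](C(=O)O)C1=C([C@@]2(C)CCCC(C)(C)C2)CC[C@@H](COC=O)C1=O | target

**Total step count:** 15.
**Longest linear sequence:** 14 (steps 1–3 and 5–15).

**Steps most likely to fail**

**1. Step 9 (key step).**
- What may go wrong: the doubly branched alkyne may enter oxidative cyclisation too slowly, so that the ketone is lost to self-condensation or decarbonylation. After ring opening, β-hydride elimination may outrun ring closure. Insertion may also occur in the opposite orientation.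
- Fallback, from 12 back to 16: the annulation is carried out stepwise with stoichiometric metals.
  - Low-valent titanium from Ti(OiPr)4 and i-PrMgCl (2 equiv) in Et2O at −78 to −40 °C couples 12 with 4-chlorobutanal at the less hindered carbon C2. Iodine then cleaves the remaining C3–Ti bond with retention. This should give the (Z)-iodo allylic alcohol F1 (carbinol epimers, of no consequence).
  - Silylation (TESCl, imidazole) keeps the alkoxide from closing a tetrahydrofuran on the chloride and gives the triethylsilyl ether F2.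
  - Iodine–lithium exchange (t-BuLi, Et2O, −78 °C) followed by warming with HMPA closes C3–C4 by intramolecular alkylation and gives the silylated cyclohexenol F3.
  - AcOH/THF/H2O removes the secondary TES group in the presence of the primary TBS ether to give the cyclohexenol F4, and Dess–Martin periodinane oxidises it to 16.

**2. Step 6.**
- What may go wrong: the syn-axial methyl group at C5 may slow methyl transfer to the β-carbon. That leaves room for direct 1,2-addition of the Grignard reagent, for 1,6-addition at the alkyne terminus, and for poor facial selectivity.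
- Fallback, from 4 back to 12: the gem-dimethyl group is installed after the quaternary centre instead of before it.
  - Sonogashira coupling of 4 with commercial 3-bromocyclohex-2-en-1-one gives the unhindered enynone F5, the parent substrate class of the copper–carbene method.
  - Methyl addition with the mirror-image ligand gives the (3S)-3-alkynyl-3-methylcyclohexanone F6, whose carbonyl carbon sits where C3' of ring B has to be.
  - Direct geminal dimethylation of the C=O group with Me2TiCl2 (from Me2Zn and TiCl4, CH2Cl2, −30 °C → rt) gives 12. Steps 4, 7 and 8 then fall away.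

**3. Step 11.**
- What may go wrong: facial selectivity at C6 may be poor on a cross-conjugated, heavily substituted dienol ether. The dienol ether may undergo protodesilylation in the aqueous medium. The new α-centre may epimerise.
- Fallback, from 18 back to 19: catalyst control is given up for separation.
  - Hydroxymethylation of 18 with aqueous formaldehyde under achiral Yb(OTf)3 catalysis (THF/H2O, rt) gives 19 together with the (6R)-hydroxymethyl epimer F7.
  - Because the two other centres are fixed, these are diastereomers and are separated by chromatography.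
  - F7 is equilibrated at C6 through its enol with a mild amine base and separated again, so that the material converges on 19.

**Further compounds**
F1 | step 9 | (1Z)-2-{(2R)-1-[(tert-butyldimethylsilyl)oxy]propan-2-yl}-6-chloro-1-iodo-1-[(1S)-1,3,3-trimethylcyclohexyl]hex-1-en-3-ol (carbinol epimers) | C[C@@H](CO[Si](C)(C)C(C)(C)C)/C(C(O)CCCCl)=C(/I)[C@@]1(C)CCCC(C)(C)C1
F2 | step 9 | triethylsilyl ether of F1 | C[C@@H](CO[Si](C)(C)C(C)(C)C)/C(C(CCCCl)O[Si](CC)(CC)CC)=C(/I)[C@@]1(C)CCCC(C)(C)C1
F3 | step 9 | triethylsilyl ether of 2-{(2R)-1-[(tert-butyldimethylsilyl)oxy]propan-2-yl}-3-[(1S)-1,3,3-trimethylcyclohexyl]cyclohex-2-en-1-ol | C[C@@H](CO[Si](C)(C)C(C)(C)C)C1=C([C@@]2(C)CCCC(C)(C)C2)CCCC1O[Si](CC)(CC)CC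
F4 | step 9 | 2-{(2R)-1-[(tert-butyldimethylsilyl)oxy]propan-2-yl}-3-[(1S)-1,3,3-trimethylcyclohexyl]cyclohex-2-en-1-ol (carbinol epimers) | C[C@@H](CO[Si](C)(C)C(C)(C)C)C1=C([C@@]2(C)CCCC(C)(C)C2)CCCC1O
F5 | step 6 | 3-{(3R)-4-[(tert-butyldimethylsilyl)oxy]-3-methylbut-1-yn-1-yl}cyclohex-2-en-1-one | C[C@@H](CO[Si](C)(C)C(C)(C)C)C#CC1=CC(=O)CCC1
F6 | step 6 | (3S)-3-{(3R)-4-[(tert-butyldimethylsilyl)oxy]-3-methylbut-1-yn-1-yl}-3-methylcyclohexan-1-one | C[C@@H](CO[Si](C)(C)C(C)(C)C)C#C[C@@]1(C)CCCC(=O)C1
F7 | step 11 | (6R)-2-{(2R)-1-[(tert-butyldimethylsilyl)oxy]propan-2-yl}-6-(hydroxymethyl)-3-[(1S)-1,3,3-trimethylcyclohexyl]cyclohex-2-en-1-one | C[C@@H](CO[Si](C)(C)C(C)(C)C)C1=C([C@@]2(C)CCCC(C)(C)C2)CC[C@H](CO)C1=O
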